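**Retrosynthetic overview**
- Target 30 ← PMB removal, HWE methylenation of an α-phosphono lactone, and mesylate elimination to the 2E-enone from the bridged isoxazoline 25 (masked C1 ketone / C3 hydroxyl).
- The ten-membered ring is closed by an intramolecular nitrile oxide–alkene [3+2] cycloaddition (C1–C2 and O–C3 bonds) of oxime 22; the exocyclic methylene is installed only afterwards, so the terminal vinyl is the only reactive dipolarophile.
- trans-γ-Lactone 17 (C7, C8) ← 5-exo opening of an erythro epoxy phosphonoacetate; the epoxide comes from hydroxyl-directed epoxidation of (E)-allylic alcohol 14.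
- C6 ← chelation-controlled alkynylzinc addition of alkyne 4 to aldehyde 9; C4/C5 ← (E)-crotylboration of (R)-glyceraldehyde acetonide; C10 ← (R)-lactic acid by self-regeneration of the stereocentre.
- Ring order: γ-lactone (step 11) → ten-membered carbocycle with bridging isoxazoline (step 17) → isoxazoline opened (step 18).

Assumption: C1–C15 are the germacranolide positions of the target (C12 lactone carbonyl, C13 exocyclic CH2); centres formed as inconsequential mixtures (C11 in 17–28, C3 in 25–27) carry no descriptor. The route is a proposal and has not been run.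

**Route**

Step 1
Reactants: 1 (R)-lactic acid
Product: 2 (2R,5R)-2-tert-butyl-5-methyl-1,3-dioxolan-4-one
Conditions: t-BuCHO, TsOH·H2O (cat.), H2SO4 (cat.), pentane, reflux, Dean–Stark; recrystallise the cis isomer
Reagents that add atoms: pivalaldehyde, CC(C)(C)C=O
Why: Acid-catalysed acetalisation gives mainly the cis acetal, so the lactic acid centre creates a relay centre at C2 (Seebach self-regeneration of stereocentres).

Step 2
Reactants: 2 (2R,5R)-2-tert-butyl-5-methyl-1,3-dioxolan-4-one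
Product: 4 (2R,5S)-2-tert-butyl-5-methyl-5-(prop-2-yn-1-yl)-1,3-dioxolan-4-one, via lithium enolate 3 (not isolated)
Conditions: LiN(i-Pr)2, THF, −78 °C; HC≡CCH2Br, −78 → −30 °C
Reagents that add atoms: propargyl bromide, C#CCBr
Why: Enolate alkylation anti to the tert-butyl group sets the quaternary carbinol carbon (future C10, S) with high diastereoselectivity, controlled only by the acetal centre.

Step 3
Reactants: 5 (R)-2,2-dimethyl-1,3-dioxolane-4-carbaldehyde
Product: 6 (1S,2S)-1-[(4R)-2,2-dimethyl-1,3-dioxolan-4-yl]-2-methylbut-3-en-1-ol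
Conditions: (E)-crotylB(pin), toluene, 23 °C, 24 h; aqueous work-up
Reagents that add atoms: (E)-crotylboronic acid pinacol ester, C/C=C/CB1OC(C)(C)C(C)(C)O1
Why: Crotylboration through a chair Zimmerman–Traxler transition state: the E geometry gives Me/OH anti (C4/C5) and the dioxolane centre directs attack anti to its oxygen (Felkin–Cornforth, roughly 85:15 expected; minor isomer removed by chromatography).

Step 4
Reactants: 6 (1S,2S)-1-[(4R)-2,2-dimethyl-1,3-dioxolan-4-yl]-2-methylbut-3-en-1-ol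
Product: 7 (4R)-4-{(1S,2S)-1-[(4-methoxybenzyl)oxy]-2-methylbut-3-en-1-yl}-2,2-dimethyl-1,3-dioxolane
Conditions: NaH, PMBCl, n-Bu4NI (cat.), THF/DMF, 0 °C → rt
Reagents that add atoms: 4-methoxybenzyl chloride, COc1ccc(CCl)cc1
Why: Williamson etherification protects C5–OH as a chelating ether needed in step 6 and removable oxidatively at the end.

Step 5
Reactants: 7 (4R)-4-{(1S,2S)-1-[(4-methoxybenzyl)oxy]-2-methylbut-3-en-1-yl}-2,2-dimethyl-1,3-dioxolane
Product: 9 (2S,3S)-2-[(4-methoxybenzyl)oxy]-3-methylpent-4-enal, via diol 8 (not isolated)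
Conditions: H5IO6, EtOAc, 0 °C → rt
Reagents that add atoms: none
Why: Periodic acid hydrolyses the terminal acetonide and cleaves the glycol (Malaprade); the controlling glyceraldehyde carbon becomes the C6 aldehyde, which is used crude to avoid epimerisation.

Step 6
Reactants: 4 (2R,5S)-2-tert-butyl-5-methyl-5-(prop-2-yn-1-yl)-1,3-dioxolan-4-one; 9 (2S,3S)-2-[(4-methoxybenzyl)oxy]-3-methylpent-4-enal
Product: 12 (2R,5S)-2-tert-butyl-5-{(4S,5S,6S)-4-hydroxy-5-[(4-methoxybenzyl)oxy]-6-methyloct-7-en-2-yn-1-yl}-5-methyl-1,3-dioxolan-4-one, via lithium acetylide 10 (not isolated), via alkynylzinc bromide 11 (not isolated)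
Conditions: 4, LiN(i-Pr)2, THF, −78 °C; ZnBr2, −78 → 0 °C; then 9, Et2O, −78 → −20 °C
Reagents that add atoms: none
Why: Alkynylzinc addition under Cram-chelate control (divalent zinc bridges the carbonyl and PMB-ether oxygens) gives the 5,6-syn carbinol (C6, S); the hindered, non-enolisable dioxolanone should tolerate the acetylide.

Step 7
Reactants: 12 (2R,5S)-2-tert-butyl-5-{(4S,5S,6S)-4-hydroxy-5-[(4-methoxybenzyl)oxy]-6-methyloct-7-en-2-yn-1-yl}-5-methyl-1,3-dioxolan-4-one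
Product: 13 (2S,4E,6S,7S,8S)-7-[(4-methoxybenzyl)oxy]-2,8-dimethyldeca-4,9-diene-1,2,6-triol
Conditions: NaAlH2(OCH2CH2OMe)2 (excess), THF, 0 °C → rt; aq. NaOH work-up
Reagents that add atoms: none
Why: Alkoxide-directed trans-hydroalumination gives the (E)-allylic alcohol, and the same hydride reduces the dioxolanone to the C1/C10 diol, releasing the relay acetal as neopentyl alcohol.

Step 8
Reactants: 13 (2S,4E,6S,7S,8S)-7-[(4-methoxybenzyl)oxy]-2,8-dimethyldeca-4,9-diene-1,2,6-triol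
Product: 14 (2E,4S,5S,6S)-5-[(4-methoxybenzyl)oxy]-6-methyl-1-[(4S)-2,2,4-trimethyl-1,3-dioxolan-4-yl]octa-2,7-dien-4-ol
Conditions: Me2C(OMe)2, PPTS (cat.), CH2Cl2, 0 °C → rt
Reagents that add atoms: 2,2-dimethoxypropane, COC(C)(C)OC
Why: Acetonide formation on the only 1,2-diol masks the tertiary hydroxyl, which would otherwise compete as a homoallylic director in step 9.

Step 9
Reactants: 14 (2E,4S,5S,6S)-5-[(4-methoxybenzyl)oxy]-6-methyl-1-[(4S)-2,2,4-trimethyl-1,3-dioxolan-4-yl]octa-2,7-dien-4-ol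
Product: 15 (1R,2S,3S)-2-[(4-methoxybenzyl)oxy]-3-methyl-1-[(2R,3R)-3-{[(4S)-2,2,4-trimethyl-1,3-dioxolan-4-yl]methyl}oxiran-2-yl]pent-4-en-1-ol
Conditions: VO(acac)2 (5 mol %), t-BuOOH, CH2Cl2, 0 °C → rt
Reagents that add atoms: tert-butyl hydroperoxide, CC(C)(C)OO
Why: Vanadium-catalysed hydroxyl-directed epoxidation of the secondary (E)-allylic alcohol favours the erythro epoxy alcohol (about 4:1 expected, separable), fixing the epoxide face from C6 and leaving the terminal vinyl untouched.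

Step 10
Reactants: 15 (1R,2S,3S)-2-[(4-methoxybenzyl)oxy]-3-methyl-1-[(2R,3R)-3-{[(4S)-2,2,4-trimethyl-1,3-dioxolan-4-yl]methyl}oxiran-2-yl]pent-4-en-1-ol
Product: 16 2-(diethoxyphosphoryl)acetate ester of 15 at the C6 hydroxyl
Conditions: (EtO)2P(O)CH2CO2H, DCC, DMAP (cat.), CH2Cl2, 0 °C → rt
Reagents that add atoms: (diethoxyphosphoryl)acetic acid, CCOP(=O)(CC(=O)O)OCC
Why: Steglich esterification tethers the C11–C12 unit together with the phosphonate that later delivers the exocyclic methylene.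

Step 11
Reactants: 16 2-(diethoxyphosphoryl)acetate ester of 15 at the C6 hydroxyl
Product: 17 diethyl [(4R,5S)-4-{(1R)-1-hydroxy-2-[(4S)-2,2,4-trimethyl-1,3-dioxolan-4-yl]ethyl}-5-{(1S,2S)-1-[(4-methoxybenzyl)oxy]-2-methylbut-3-en-1-yl}-2-oxooxolan-3-yl]phosphonate
Conditions: NaH, THF, 0 → 65 °C; AcOH quench
Reagents that add atoms: none
Why: The phosphonate-stabilised carbanion opens the epoxide 5-exo-tet at C7 with inversion (intramolecular SN2 alkylation), forming the C7–C11 bond and the trans-γ-lactone and freeing C8–OH (R); the alkoxide is quenched internally by the acidic α-phosphono C–H.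

Step 12
Reactants: 17 diethyl [(4R,5S)-4-{(1R)-1-hydroxy-2-[(4S)-2,2,4-trimethyl-1,3-dioxolan-4-yl]ethyl}-5-{(1S,2S)-1-[(4-methoxybenzyl)oxy]-2-methylbut-3-en-1-yl}-2-oxooxolan-3-yl]phosphonate
Product: 18 C8 (2Z)-2-methylbut-2-enoate (angelate) of 17
Conditions: angelic acid, 2,4,6-Cl3C6H2COCl, Et3N, toluene, rt; then 17, 80 °C
Reagents that add atoms: angelic acid, C/C=C(/C)C(=O)O
Why: Yamaguchi esterification through the mixed anhydride without a nucleophilic catalyst acylates the hindered alcohol with retention at C8 and avoids Z → E isomerisation to the tiglate.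

Step 13
Reactants: 18 C8 (2Z)-2-methylbut-2-enoate (angelate) of 17
Product: 19 C1/C10 diol from 18 (acetonide removed)
Conditions: AcOH/H2O (4:1), 40 °C
Reagents that add atoms: none
Why: Mild acid hydrolysis removes the acetonide while the PMB ether, lactone, phosphonate and angelate survive.

Step 14
Reactants: 19 C1/C10 diol from 18 (acetonide removed)
Product: 20 C1 aldehyde with free tertiary C10 hydroxyl
Conditions: IBX, DMSO, 23 °C
Reagents that add atoms: none
Why: IBX oxidises the primary alcohol only; the tertiary alcohol is inert and IBX does not cleave 1,2-diols.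

Step 15
Reactants: 20 C1 aldehyde with free tertiary C10 hydroxyl
Product: 21 C10 acetate of 20
Conditions: Ac2O, Et3N, DMAP (cat.), CH2Cl2, 23 °C
Reagents that add atoms: acetic anhydride, CC(=O)OC(C)=O
Why: DMAP-catalysed acylation of the only free hydroxyl, done before oxime formation so the later nitrile oxide has no free α-hydroxyl that could fragment in a retro-cyanohydrin manner.

Step 16
Reactants: 21 C10 acetate of 20
Product: 22 (E)-aldoxime of 21
Conditions: NH2OH·HCl, NaOAc, MeOH, 0 °C → rt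
Reagents that add atoms: hydroxylamine hydrochloride, Cl.NO
Why: Condensation with the non-enolisable aldehyde is much faster than attack on the esters.

Step 17
Reactants: 22 (E)-aldoxime of 21
Product: 25 bridged 2-isoxazoline macrocycle (C1=N–O–C3 across the ten-membered ring; 10-OAc; 8-OAng; 5-OPMB; 11-phosphono-12,6-olide), via hydroximoyl chloride 23 (not isolated), via nitrile oxide 24 (not isolated)
Conditions: NCS, DMF, 23 °C; then syringe-pump addition (12 h) to Et3N, CH2Cl2, 40 °C (final 1 mM)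
Reagents that add atoms: none
Why: Oxime chlorination and dehydrochlorination give a hindered tertiary nitrile oxide that undergoes intramolecular 1,3-dipolar cycloaddition with the terminal vinyl in the usual 5-substituted sense (C1–C2 and O–C3 bonds), closing the ten-membered carbocycle; the new C3 centre is removed later.

Step 18
Reactants: 25 bridged 2-isoxazoline macrocycle
Product: 26 C1 ketone / C3 alcohol (β-hydroxy ketone) from 25
Conditions: Mo(CO)6, MeCN/H2O (10:1), 80 °C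
Reagents that add atoms: water, O
Why: Reductive N–O cleavage and hydrolysis of the resulting imine unmask the aldol unit without hydrogenation conditions that would touch the alkenes.

Step 19
Reactants: 26 C1 ketone / C3 alcohol (β-hydroxy ketone) from 25
Product: 28 2E-enone (1-oxo-2-ene) with 11-phosphono lactone, via mesylate 27 (not isolated)
Conditions: MsCl, Et3N, CH2Cl2, 0 °C → rt
Reagents that add atoms: none
Why: Mesylation of the only free hydroxyl and E1cB elimination give the conjugated (E)-enone; C10 is quaternary so no other enolisation is possible.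

Step 20
Reactants: 28 2E-enone (1-oxo-2-ene) with 11-phosphono lactone
Product: 29 5-O-(4-methoxybenzyl) ether of the target
Conditions: aq. HCHO (37%), K2CO3, THF, 0 °C → rt
Reagents that add atoms: formaldehyde, C=O
Why: Horner–Wadsworth–Emmons olefination of the α-phosphono lactone with formaldehyde gives the α-methylene lactone under conditions mild enough for the acetate and angelate.

Step 21
Reactants: 29 5-O-(4-methoxybenzyl) ether of the target
Product: 30 target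
Conditions: DDQ, CH2Cl2/pH 7 buffer (10:1), 0 °C → rt
Reagents that add atoms: none
Why: Oxidative PMB cleavage frees C5–OH without touching the enone, the methylene lactone or the esters.

**Compound list**
1 | (R)-lactic acid, (2R)-2-hydroxypropanoic acid | C[C@@H](O)C(=O)O | starting material
2 | (2R,5R)-2-tert-butyl-5-methyl-1,3-dioxolan-4-one | O=C1O[C@H](C(C)(C)C)O[C@@H]1C | intermediate
3 | lithium (2R)-2-tert-butyl-5-methyl-1,3-dioxol-4-olate (enolate of 2) | CC1=C(O[Li])O[C@H](C(C)(C)C)O1 | intermediate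
4 | (2R,5S)-2-tert-butyl-5-methyl-5-(prop-2-yn-1-yl)-1,3-dioxolan-4-one | O=C1O[C@H](C(C)(C)C)O[C@@]1(C)CC#C | intermediate
5 | (R)-2,2-dimethyl-1,3-dioxolane-4-carbaldehyde ((R)-glyceraldehyde acetonide) | CC1(C)OC[C@H](C=O)O1 | starting material
6 | (1S,2S)-1-[(4R)-2,2-dimethyl-1,3-dioxolan-4-yl]-2-methylbut-3-en-1-ol | CC1(C)OC[C@H]([C@@H](O)[C@@H](C)C=C)O1 | intermediate
7 | (4R)-4-{(1S,2S)-1-[(4-methoxybenzyl)oxy]-2-methylbut-3-en-1-yl}-2,2-dimethyl-1,3-dioxolane | CC1(C)OC[C@H]([C@@H](OCc2ccc(OC)cc2)[C@@H](C)C=C)O1 | intermediate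
8 | (2R,3S,4S)-3-[(4-methoxybenzyl)oxy]-4-methylhex-5-ene-1,2-diol | OC[C@@H](O)[C@@H](OCc1ccc(OC)cc1)[C@@H](C)C=C | intermediate
9 | (2S,3S)-2-[(4-methoxybenzyl)oxy]-3-methylpent-4-enal | O=C[C@@H](OCc1ccc(OC)cc1)[C@@H](C)C=C | intermediate
10 | lithium acetylide of 4 | [Li]C#CC[C@]1(C)O[C@@H](C(C)(C)C)OC1=O | intermediate
11 | alkynylzinc bromide from 4 | Br[Zn]C#CC[C@]1(C)O[C@@H](C(C)(C)C)OC1=O | intermediate
12 | (2R,5S)-2-tert-butyl-5-{(4S,5S,6S)-4-hydroxy-5-[(4-methoxybenzyl)oxy]-6-methyloct-7-en-2-yn-1-yl}-5-methyl-1,3-dioxolan-4-one | C=C[C@H](C)[C@H](OCc1ccc(OC)cc1)[C@@H](O)C#CC[C@]2(C)O[C@@H](C(C)(C)C)OC2=O | intermediate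
13 | (2S,4E,6S,7S,8S)-7-[(4-methoxybenzyl)oxy]-2,8-dimethyldeca-4,9-diene-1,2,6-triol | C=C[C@H](C)[C@H](OCc1ccc(OC)cc1)[C@@H](O)/C=C/C[C@](C)(O)CO | intermediate
14 | (2E,4S,5S,6S)-5-[(4-methoxybenzyl)oxy]-6-methyl-1-[(4S)-2,2,4-trimethyl-1,3-dioxolan-4-yl]octa-2,7-dien-4-ol | C=C[C@H](C)[C@H](OCc1ccc(OC)cc1)[C@@H](O)/C=C/C[C@@]2(C)COC(C)(C)O2 | intermediate
15 | (1R,2S,3S)-2-[(4-methoxybenzyl)oxy]-3-methyl-1-[(2R,3R)-3-{[(4S)-2,2,4-trimethyl-1,3-dioxolan-4-yl]methyl}oxiran-2-yl]pent-4-en-1-ol | C=C[C@H](C)[C@H](OCc1ccc(OC)cc1)[C@@H](O)[C@H]2O[C@@H]2C[C@@]3(C)COC(C)(C)O3 | intermediate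
16 | 2-(diethoxyphosphoryl)acetate ester of 15 at the C6 hydroxyl | C=C[C@H](C)[C@H](OCc1ccc(OC)cc1)[C@@H](OC(=O)CP(=O)(OCC)OCC)[C@H]2O[C@@H]2C[C@@]3(C)COC(C)(C)O3 | intermediate
17 | diethyl [(4R,5S)-4-{(1R)-1-hydroxy-2-[(4S)-2,2,4-trimethyl-1,3-dioxolan-4-yl]ethyl}-5-{(1S,2S)-1-[(4-methoxybenzyl)oxy]-2-methylbut-3-en-1-yl}-2-oxooxolan-3-yl]phosphonate (C3 epimers) | C=C[C@H](C)[C@H](OCc1ccc(OC)cc1)[C@H]2OC(=O)C(P(=O)(OCC)OCC)[C@@H]2[C@H](O)C[C@@]3(C)COC(C)(C)O3 | intermediate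
18 | (1R)-1-[(2S,3R)-4-(diethoxyphosphoryl)-2-{(1S,2S)-1-[(4-methoxybenzyl)oxy]-2-methylbut-3-en-1-yl}-5-oxooxolan-3-yl]-2-[(4S)-2,2,4-trimethyl-1,3-dioxolan-4-yl]ethyl (2Z)-2-methylbut-2-enoate | C=C[C@H](C)[C@H](OCc1ccc(OC)cc1)[C@H]2OC(=O)C(P(=O)(OCC)OCC)[C@@H]2[C@H](OC(=O)/C(C)=C\C)C[C@@]3(C)COC(C)(C)O3 | intermediate
19 | (1R,3S)-1-[the oxolan-3-yl unit of 18]-3,4-dihydroxy-3-methylbutyl (2Z)-2-methylbut-2-enoate | C=C[C@H](C)[C@H](OCc1ccc(OC)cc1)[C@H]2OC(=O)C(P(=O)(OCC)OCC)[C@@H]2[C@H](OC(=O)/C(C)=C\C)C[C@](C)(O)CO | intermediate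
20 | (1R,3S)-1-[the oxolan-3-yl unit of 18]-3-hydroxy-3-methyl-4-oxobutyl (2Z)-2-methylbut-2-enoate | C=C[C@H](C)[C@H](OCc1ccc(OC)cc1)[C@H]2OC(=O)C(P(=O)(OCC)OCC)[C@@H]2[C@H](OC(=O)/C(C)=C\C)C[C@](C)(O)C=O | intermediate
21 | (1R,3S)-3-acetoxy-1-[the oxolan-3-yl unit of 18]-3-methyl-4-oxobutyl (2Z)-2-methylbut-2-enoate | C=C[C@H](C)[C@H](OCc1ccc(OC)cc1)[C@H]2OC(=O)C(P(=O)(OCC)OCC)[C@@H]2[C@H](OC(=O)/C(C)=C\C)C[C@](C)(OC(C)=O)C=O | intermediate
22 | (1R,3S,4E)-3-acetoxy-4-(hydroxyimino)-1-[the oxolan-3-yl unit of 18]-3-methylbutyl (2Z)-2-methylbut-2-enoate | C=C[C@H](C)[C@H](OCc1ccc(OC)cc1)[C@H]2OC(=O)C(P(=O)(OCC)OCC)[C@@H]2[C@H](OC(=O)/C(C)=C\C)C[C@](C)(OC(C)=O)/C=N/O | intermediate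
23 | hydroximoyl chloride of 22 (C1 bears Cl and =N–OH) | C=C[C@H](C)[C@H](OCc1ccc(OC)cc1)[C@H]2OC(=O)C(P(=O)(OCC)OCC)[C@@H]2[C@H](OC(=O)/C(C)=C\C)C[C@](C)(OC(C)=O)C(Cl)=NO | intermediate
24 | nitrile oxide from 23 (C1≡N+–O−) | C=C[C@H](C)[C@H](OCc1ccc(OC)cc1)[C@H]2OC(=O)C(P(=O)(OCC)OCC)[C@@H]2[C@H](OC(=O)/C(C)=C\C)C[C@](C)(OC(C)=O)C#[N+][O-] | intermediate
25 | bridged 2-isoxazoline macrocycle: ten-membered carbocycle C1–C10 with C1=N–O–C3 bridge, trans-12,6-lactone bearing P(O)(OEt)2 at C11, 5-OPMB, 8-OAng, 10-OAc, 4-Me; C4, C5, C6, C7, C8, C10 arranged as in 30; C3 and C11 epimers | CCOP(=O)(OCC)C1C(=O)O[C@@H]2[C@@H](OCc3ccc(OC)cc3)[C@@H](C)C4CC(=NO4)[C@@](C)(OC(C)=O)C[C@@H](OC(=O)/C(C)=C\C)[C@@H]12 | intermediate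
26 | 3-hydroxy-1-oxo macrocycle from 25 (β-hydroxy ketone; other groups and centres as in 25) | CCOP(=O)(OCC)C1C(=O)O[C@@H]2[C@@H](OCc3ccc(OC)cc3)[C@@H](C)C(O)CC(=O)[C@@](C)(OC(C)=O)C[C@@H](OC(=O)/C(C)=C\C)[C@@H]12 | intermediate
27 | C3 methanesulfonate of 26 | CCOP(=O)(OCC)C1C(=O)O[C@@H]2[C@@H](OCc3ccc(OC)cc3)[C@@H](C)C(OS(C)(=O)=O)CC(=O)[C@@](C)(OC(C)=O)C[C@@H](OC(=O)/C(C)=C\C)[C@@H]12 | intermediate
28 | 10-acetoxy-8-angeloyloxy-11-(diethoxyphosphoryl)-5-[(4-methoxybenzyl)oxy]-1-oxo-13-norgermacr-2E-en-12,6-olide (centres as in 30; C11 epimers) | CCOP(=O)(OCC)C1C(=O)O[C@@H]2[C@@H](OCc3ccc(OC)cc3)[C@@H](C)/C=C/C(=O)[C@@](C)(OC(C)=O)C[C@@H](OC(=O)/C(C)=C\C)[C@@H]12 | intermediate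
29 | 5-O-(4-methoxybenzyl) ether of 30 | C=C1C(=O)O[C@@H]2[C@@H](OCc3ccc(OC)cc3)[C@@H](C)/C=C/C(=O)[C@@](C)(OC(C)=O)C[C@@H](OC(=O)/C(C)=C\C)[C@@H]12 | intermediate
30 | CNP0259154.2: (4S,5S,6S,7R,8R,10S)-10-acetoxy-8-angeloyloxy-5-hydroxy-1-oxogermacra-2E,11(13)-dien-12,6-olide | C=C1C(=O)O[C@@H]2[C@@H](O)[C@@H](C)/C=C/C(=O)[C@@](C)(OC(C)=O)C[C@@H](OC(=O)/C(C)=C\C)[C@@H]12 | target

**Count**
Total steps: 21. Longest linear sequence: 19 (steps 3–5, then 6–21, from 5); the other branch is steps 1–2.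

**Steps most likely to fail**

Step 17 (ten-membered ring by nitrile oxide cycloaddition). The risk is furoxan dimerisation or oligomerisation outrunning closure of a medium ring.

Step 11 (lactone-forming epoxide opening; it also depends on the moderate erythro selectivity of step 9). The risks are a sluggish ester-tethered SN2, 6-endo opening, or attack of the alkoxide on phosphorus. Fallback: set out from allylic alcohol 14 and esterify with (diethoxyphosphoryl)acetic acid (DCC, DMAP) to the phosphonoacetate F1. Diazo transfer (4-acetamidobenzenesulfonyl azide, DBU, MeCN) gives the diazo ester F2. Rh2(OAc)4-catalysed intramolecular cyclopropanation of the (E)-alkene, with the C5 side chain on the convex face, gives the cyclopropane-fused lactone F3, in which C11 is bonded to both C7 and C8. Homoconjugate opening at C8 with inversion by caesium angelate (angelic acid, Cs2CO3, DMF, 60 °C) returns to the route at angelate 18, bypassing 15–17 and therefore also the directed epoxidation.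

Step 6 (fragment coupling). The risks are attack of the acetylide on the dioxolanone or erosion of chelation control. Fallback: set out from 4 and reduce first with LiAlH4 to the alkynediol F4, then protect with Me2C(OMe)2/PPTS as the acetonide F5. Deprotonation with n-BuLi, transmetalation with ZnBr2 and addition to 9 gives the propargylic alcohol F6. Reduction with NaAlH2(OCH2CH2OMe)2 returns to the route at 14, bypassing 12 and 13.

**Further compounds**
F1 | step 11 | (2E,4S,5S,6S)-5-[(4-methoxybenzyl)oxy]-6-methyl-1-[(4S)-2,2,4-trimethyl-1,3-dioxolan-4-yl]octa-2,7-dien-4-yl 2-(diethoxyphosphoryl)acetate | C=C[C@H](C)[C@H](OCc1ccc(OC)cc1)[C@@H](OC(=O)CP(=O)(OCC)OCC)/C=C/C[C@@]2(C)COC(C)(C)O2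
F2 | step 11 | (2E,4S,5S,6S)-5-[(4-methoxybenzyl)oxy]-6-methyl-1-[(4S)-2,2,4-trimethyl-1,3-dioxolan-4-yl]octa-2,7-dien-4-yl 2-diazo-2-(diethoxyphosphoryl)acetate | C=C[C@H](C)[C@H](OCc1ccc(OC)cc1)[C@@H](OC(=O)C(=[N+]=[N-])P(=O)(OCC)OCC)/C=C/C[C@@]2(C)COC(C)(C)O2
F3 | step 11 | diethyl [(1S,4S,5R,6S)-4-{(1S,2S)-1-[(4-methoxybenzyl)oxy]-2-methylbut-3-en-1-yl}-2-oxo-6-{[(4S)-2,2,4-trimethyl-1,3-dioxolan-4-yl]methyl}-3-oxabicyclo[3.1.0]hexan-1-yl]phosphonate | C=C[C@H](C)[C@H](OCc1ccc(OC)cc1)[C@H]2OC(=O)[C@@]3(P(=O)(OCC)OCC)[C@@H]2[C@@H]3C[C@@]4(C)COC(C)(C)O4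
F4 | step 6 | (2S)-2-methylpent-4-yne-1,2-diol | C#CC[C@](C)(O)CO
F5 | step 6 | (4S)-2,2,4-trimethyl-4-(prop-2-yn-1-yl)-1,3-dioxolane | C#CC[C@@]1(C)COC(C)(C)O1
F6 | step 6 | (4S,5S,6S)-5-[(4-methoxybenzyl)oxy]-6-methyl-1-[(4S)-2,2,4-trimethyl-1,3-dioxolan-4-yl]oct-7-en-2-yn-4-ol | C=C[C@H](C)[C@H](OCc1ccc(OC)cc1)[C@@H](O)C#CC[C@@]2(C)COC(C)(C)O2
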